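**Plan**

- Retrosynthesis: the acetate is removed; ring A (butenolide: O1, C2 carbonyl, C3, C4, C5) is cut at O1–C2 and C3=C4 back to a ketone at C4; the bond between the acetoxy carbon and its allylic CH2 is cut (key step); ring B (the alkylidene lactone) is cut at its acyl C–O bond and its exocyclic C=C; the chain is farnesol less its terminal three carbons.
- Enabling feature: C5 and C4 of ring A and the acetoxy carbon, with O1 and the acetate oxygen, form a 1,3-dioxygenated three-carbon unit whose middle carbon C4 is at the ketone oxidation level (a dihydroxyacetone), and the acetoxy carbon bears an allylic CH2. A dioxanone azaenolate and an allylic bromide therefore make this bond.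
- Forward: farnesol is trimmed to a C10 aldehyde; a Z-selective Still–Gennari olefination with a glyceraldehyde-derived phosphonate adds the lactone carbons and ring B closes by lactonisation; the derived allylic bromide alkylates the RAMP hydrazone of 2,2-dimethyl-1,3-dioxan-5-one; ring A closes last (Wittig, then lactonisation) and the alcohol is acetylated.
- Stereochemistry: C5 of ring B (S) comes from (S)-glyceraldehyde acetonide; the acetoxy carbon (R) from the RAMP auxiliary; both E alkenes from farnesol; the Z alkylidene from the kinetically controlled Still–Gennari olefination.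

Key step: step 14

Remark on the chemistry: phosphonate 14 is used as its two C2 epimers and hydrazone 24 is drawn as the Z hydrazone expected from kinetic alkylation; both elements are erased in the following step. Aldehyde 6 is commercial and is distilled before use.

**Route**

Step 1
Reactants: 1 (2E,6E)-farnesol
Product: 2 (2E,6E)-1-(tert-butyldiphenylsilyloxy)-3,7,11-trimethyldodeca-2,6,10-triene
Conditions: TBDPSCl, imidazole, DMF, 0 °C → rt
Reagents that add atoms: tert-butyl(chloro)diphenylsilane, CC(C)(C)[Si](Cl)(c1ccccc1)c1ccccc1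
Why: Silyl ether protection of a primary allylic alcohol is routine, and the bulky TBDPS group is chosen because it should survive aqueous NBS, K2CO3 in MeOH and periodic acid.

Step 2
Reactants: 2 farnesyl TBDPS ether
Product: 3 (6E,10E)-3-bromo-12-(tert-butyldiphenylsilyloxy)-2,6,10-trimethyldodeca-6,10-dien-2-ol (racemic at C3)
Conditions: NBS, THF/H2O, 0 °C
Reagents that add atoms: N-bromosuccinimide, O=C1CCC(=O)N1Br; water, O
Why: Bromohydrin formation in aqueous THF is known to pick the terminal trisubstituted alkene of farnesyl derivatives, the bromonium ion being opened by water at the tertiary carbon (Markovnikov).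

Step 3
Reactants: 3 terminal bromohydrin
Product: 4 (2E,6E)-1-(tert-butyldiphenylsilyloxy)-10,11-epoxy-3,7,11-trimethyldodeca-2,6-diene (racemic)
Conditions: K2CO3, MeOH, rt
Reagents that add atoms: none
Why: Intramolecular Williamson displacement of bromide by the neighbouring alkoxide closes the epoxide under conditions that leave the silyl ether untouched.

Step 4
Reactants: 4 terminal epoxide
Product: 5 (4E,8E)-10-(tert-butyldiphenylsilyloxy)-4,8-dimethyldeca-4,8-dienal
Conditions: H5IO6, THF/Et2O, 0 °C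
Reagents that add atoms: none
Why: Periodic acid opens the epoxide to the glycol and cleaves it (periodate glycol cleavage), excising acetone and leaving the two internal trisubstituted alkenes alone.

Step 5
Reactants: 6 (4S)-2,2-dimethyl-1,3-dioxolane-4-carbaldehyde
Product: 7 (4R)-2,2-dimethyl-4-(2-methylprop-1-en-1-yl)-1,3-dioxolane
Conditions: i-PrPPh3I, n-BuLi, THF, 0 °C; then 6, −78 °C → rt
Reagents that add atoms: isopropyltriphenylphosphonium iodide, CC(C)[P+](c1ccccc1)(c1ccccc1)c1ccccc1.[I-]
Why: Wittig olefination with the non-stabilised isopropylidene ylide installs the 2-methylpropenyl group, and addition at low temperature should keep the α-alkoxy aldehyde from epimerising (the descriptor changes from S to R only through the priority rules).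

Step 6
Reactants: 7 alkenyl dioxolane
Product: 8 (2R)-4-methylpent-3-ene-1,2-diol
Conditions: AcOH/H2O, rt
Reagents that add atoms: none
Why: Acid-catalysed acetal hydrolysis under weakly acidic conditions should free the diol without ionising the secondary allylic alcohol.

Step 7
Reactants: 8 (2R)-diol
Product: 9 (2R)-1,2-bis(tert-butyldimethylsilyloxy)-4-methylpent-3-ene
Conditions: TBSCl, imidazole, DMF, rt
Reagents that add atoms: tert-butyl(chloro)dimethylsilane, CC(C)(C)[Si](C)(C)Cl
Why: Exhaustive silylation (silyl ether protection) sets up differentiation of the two hydroxyls by their different rates of desilylation.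

Step 8
Reactants: 9 bis-silyl ether
Product: 10 (2R)-2-(tert-butyldimethylsilyloxy)-4-methylpent-3-en-1-ol
Conditions: HF·pyridine, pyridine, THF, 0 °C
Reagents that add atoms: none
Why: Selective desilylation relies on the primary TBS ether being cleaved by buffered fluoride much faster than the hindered secondary one.

Step 9
Reactants: 10 (2R)-2-(tert-butyldimethylsilyloxy)-4-methylpent-3-en-1-ol; 11 methyl 2-[bis(2,2,2-trifluoroethoxy)phosphoryl]acetate
Product: 14 methyl (4S)-2-[bis(2,2,2-trifluoroethoxy)phosphoryl]-4-(tert-butyldimethylsilyloxy)-6-methylhept-5-enoate (both C2 epimers), via primary triflate 12 (not isolated), via sodium enolate 13 (not isolated)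
Conditions: 10, Tf2O, 2,6-lutidine, CH2Cl2, −78 °C; separately 11, NaH, THF, 0 °C; combine, 0 °C → rt
Reagents that add atoms: none
Why: SN2 C-alkylation of the stabilised phosphonoacetate carbanion by a primary triflate is a standard way to α-substituted Still–Gennari reagents, and it takes place at the CH2 next to the carbinol carbon, so that stereocentre is untouched.

Step 10
Reactants: 14 branched phosphonate; 5 C10 aldehyde
Product: 16 methyl (2Z,6E,10E)-2-[(2S)-2-(tert-butyldimethylsilyloxy)-4-methylpent-3-en-1-yl]-12-(tert-butyldiphenylsilyloxy)-6,10-dimethyldodeca-2,6,10-trienoate, via potassium carbanion 15 (not isolated)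
Conditions: KN(SiMe3)2, 18-crown-6, THF, −78 °C; then 5, −78 → −40 °C
Reagents that add atoms: none
Why: In the Still–Gennari variant of the Horner–Wadsworth–Emmons olefination the electron-poor bis(trifluoroethyl) phosphonate and the crown-complexed potassium ion make elimination from the kinetic adduct fast and irreversible, which should place the chain cis to the ester (Z).

Step 11
Reactants: 16 Z-enoate
Product: 18 (3Z,5S)-3-[(4E,8E)-10-hydroxy-4,8-dimethyldeca-4,8-dien-1-ylidene]-5-(2-methylprop-1-en-1-yl)oxolan-2-one, via dihydroxy ester 17 (not isolated)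
Conditions: HF·pyridine, pyridine, THF, 0 °C → rt; then PPTS (cat.), CH2Cl2, rt
Reagents that add atoms: none
Why: Fluoride-mediated desilylation frees both hydroxyls and the γ-hydroxy ester lactonises (5-exo-trig acyl substitution) to close ring B with retention at C5, the non-basic medium avoiding Z to E isomerisation of the alkylidene lactone by reversible conjugate addition.

Step 12
Reactants: 18 lactone alcohol
Product: 19 (3Z,5S)-3-[(4E,8E)-10-bromo-4,8-dimethyldeca-4,8-dien-1-ylidene]-5-(2-methylprop-1-en-1-yl)oxolan-2-one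
Conditions: CBr4, PPh3, CH2Cl2, 0 °C
Reagents that add atoms: carbon tetrabromide, BrC(Br)(Br)Br
Why: The Appel reaction converts a primary allylic alcohol into the bromide by SN2 displacement on the alkoxyphosphonium ion under neutral conditions that keep the E alkene and the lactone intact.

Step 13
Reactants: 20 2,2-dimethyl-1,3-dioxan-5-one; 21 (2R)-2-(methoxymethyl)pyrrolidin-1-amine (RAMP)
Product: 22 (2R)-N-(2,2-dimethyl-1,3-dioxan-5-ylidene)-2-(methoxymethyl)pyrrolidin-1-amine
Conditions: benzene, reflux, Dean–Stark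
Reagents that add atoms: none
Why: Hydrazone condensation with azeotropic removal of water is the standard preparation of this auxiliary-bearing dihydroxyacetone equivalent, and the symmetric ketone gives a single product.

Step 14
Reactants: 22 RAMP hydrazone; 19 allylic bromide
Product: 24 (3Z,5S)-3-[(4E,8E)-10-[(4R,5Z)-5-{[(2R)-2-(methoxymethyl)pyrrolidin-1-yl]imino}-2,2-dimethyl-1,3-dioxan-4-yl]-4,8-dimethyldeca-4,8-dien-1-ylidene]-5-(2-methylprop-1-en-1-yl)oxolan-2-one, via lithium azaenolate 23 (not isolated)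
Conditions: t-BuLi, THF, −78 °C; then 19 (limiting), −100 → −78 °C; pH 7 buffer at −78 °C
Reagents that add atoms: none
Why: Deprotonation of 22 gives the lithium azaenolate 23, in which lithium is chelated between the azaenolate nitrogen and the methoxymethyl oxygen, and its carbon terminus displaces bromide from 19 in an SN2 step that forms the bond between the future acetoxy carbon and the allylic CH2. The closest known reaction type is the Enders SAMP/RAMP-hydrazone alkylation of 2,2-dimethyl-1,3-dioxan-5-one with alkyl and allyl halides. No ring closes in this step. The new stereocentre (4R) is controlled by the auxiliary alone, the chelated pyrrolidine shielding one face so that the bromide enters from the other; RAMP is the antipode that gives R here, and the remote lactone centre has no say. The step needs chemoselectivity for the allylic bromide over the alkylidene lactone and SN2 over SN2′ regioselectivity. The first should be secured by the high rate of allylic displacement at −100 °C, the α-branched and β-substituted (poorly accepting) lactone alkene, the bromide as limiting reagent and the cold quench; the second by the fully substituted γ-carbon of the bromide, which also leaves the E alkene untouched.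

Step 15
Reactants: 24 alkylated hydrazone
Product: 25 (3Z,5S)-3-{(4E,8E)-10-[(4R)-2,2-dimethyl-5-oxo-1,3-dioxan-4-yl]-4,8-dimethyldeca-4,8-dien-1-ylidene}-5-(2-methylprop-1-en-1-yl)oxolan-2-one
Conditions: sat. aq. (CO2H)2, Et2O, rt
Reagents that add atoms: water, O
Why: Two-phase hydrolysis of the hydrazone with aqueous oxalic acid is the established mild cleavage for dioxanone hydrazones, which should keep the acetonide and the α-stereocentre intact while the auxiliary passes into the aqueous phase.

Step 16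
Reactants: 25 ketone
Product: 26 methyl (2E)-2-[(4R)-4-{(2E,6E)-3,7-dimethyl-10-[(3Z,5S)-5-(2-methylprop-1-en-1-yl)-2-oxooxolan-3-ylidene]deca-2,6-dien-1-yl}-2,2-dimethyl-1,3-dioxan-5-ylidene]acetate
Conditions: Ph3P=CHCO2Me, toluene, 60 °C
Reagents that add atoms: methyl (triphenylphosphoranylidene)acetate, COC(=O)C=P(c1ccccc1)(c1ccccc1)c1ccccc1
Why: Wittig olefination of the activated α,α′-dialkoxy ketone with a stabilised, weakly basic ylide should put the ester on the side of the unsubstituted C6, because the other geometry would force the C4 substituent axial against the axial methyl of the acetonide to escape allylic 1,3-strain.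

Step 17
Reactants: 26 ylidene ester
Product: 28 4-{(1R,3E,7E)-1-hydroxy-4,8-dimethyl-11-[(3Z,5S)-5-(2-methylprop-1-en-1-yl)-2-oxooxolan-3-ylidene]undeca-3,7-dien-1-yl}furan-2(5H)-one, via diol ester 27 (not isolated)
Conditions: AcOH/THF/H2O, 40 °C
Reagents that add atoms: none
Why: Acid-catalysed acetal hydrolysis frees both hydroxyls and the primary one, held cis to the ester across the alkene, lactonises at once (5-exo-trig acyl substitution) to close ring A without breaking the carbinol C–O bond.

Step 18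
Reactants: 28 hydroxy butenolide
Product: 29 (1R,3E,7E)-4,8-dimethyl-11-[(3Z,5S)-5-(2-methylprop-1-en-1-yl)-2-oxooxolan-3-ylidene]-1-(5-oxo-2,5-dihydrofuran-3-yl)undeca-3,7-dien-1-yl acetate
Conditions: Ac2O, pyridine, DMAP (cat.), CH2Cl2, 0 °C
Reagents that add atoms: acetic anhydride, CC(=O)OC(C)=O
Why: DMAP-catalysed acylation of the secondary alcohol proceeds at oxygen with retention and gives the target.

**Compound list**

1 | (2E,6E)-farnesol | OC/C=C(\C)CC/C=C(\C)CCC=C(C)C | starting material
2 | (2E,6E)-1-(tert-butyldiphenylsilyloxy)-3,7,11-trimethyldodeca-2,6,10-triene | CC(C)(C)[Si](OC/C=C(\C)CC/C=C(\C)CCC=C(C)C)(c1ccccc1)c1ccccc1 | intermediate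
3 | (6E,10E)-3-bromo-12-(tert-butyldiphenylsilyloxy)-2,6,10-trimethyldodeca-6,10-dien-2-ol (racemic at C3) | CC(C)(C)[Si](OC/C=C(\C)CC/C=C(\C)CCC(Br)C(C)(C)O)(c1ccccc1)c1ccccc1 | intermediate
4 | (2E,6E)-1-(tert-butyldiphenylsilyloxy)-10,11-epoxy-3,7,11-trimethyldodeca-2,6-diene (racemic) | CC(C)(C)[Si](OC/C=C(\C)CC/C=C(\C)CCC1OC1(C)C)(c1ccccc1)c1ccccc1 | intermediate
5 | (4E,8E)-10-(tert-butyldiphenylsilyloxy)-4,8-dimethyldeca-4,8-dienal | CC(C)(C)[Si](OC/C=C(\C)CC/C=C(\C)CCC=O)(c1ccccc1)c1ccccc1 | intermediate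
6 | (4S)-2,2-dimethyl-1,3-dioxolane-4-carbaldehyde ((S)-glyceraldehyde acetonide) | CC1(C)OC[C@@H](C=O)O1 | starting material
7 | (4R)-2,2-dimethyl-4-(2-methylprop-1-en-1-yl)-1,3-dioxolane | CC1(C)OC[C@@H](C=C(C)C)O1 | intermediate
8 | (2R)-4-methylpent-3-ene-1,2-diol | OC[C@@H](C=C(C)C)O | intermediate
9 | (2R)-1,2-bis(tert-butyldimethylsilyloxy)-4-methylpent-3-ene | CC(C)(C)[Si](C)(C)OC[C@@H](C=C(C)C)O[Si](C)(C)C(C)(C)C | intermediate
10 | (2R)-2-(tert-butyldimethylsilyloxy)-4-methylpent-3-en-1-ol | OC[C@@H](C=C(C)C)O[Si](C)(C)C(C)(C)C | intermediate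
11 | methyl 2-[bis(2,2,2-trifluoroethoxy)phosphoryl]acetate | COC(=O)CP(=O)(OCC(F)(F)F)OCC(F)(F)F | starting material
12 | (2R)-2-(tert-butyldimethylsilyloxy)-4-methylpent-3-en-1-yl trifluoromethanesulfonate | FC(F)(F)S(=O)(=O)OC[C@@H](C=C(C)C)O[Si](C)(C)C(C)(C)C | intermediate
13 | sodium [bis(2,2,2-trifluoroethoxy)phosphoryl](methoxycarbonyl)methanide | [Na+].COC(=O)[CH-]P(=O)(OCC(F)(F)F)OCC(F)(F)F | intermediate
14 | methyl (4S)-2-[bis(2,2,2-trifluoroethoxy)phosphoryl]-4-(tert-butyldimethylsilyloxy)-6-methylhept-5-enoate (both C2 epimers) | COC(=O)C(C[C@@H](C=C(C)C)O[Si](C)(C)C(C)(C)C)P(=O)(OCC(F)(F)F)OCC(F)(F)F | intermediate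
15 | potassium salt of 14 deprotonated at C2 | [K+].COC(=O)[C-](C[C@@H](C=C(C)C)O[Si](C)(C)C(C)(C)C)P(=O)(OCC(F)(F)F)OCC(F)(F)F | intermediate
16 | methyl (2Z,6E,10E)-2-[(2S)-2-(tert-butyldimethylsilyloxy)-4-methylpent-3-en-1-yl]-12-(tert-butyldiphenylsilyloxy)-6,10-dimethyldodeca-2,6,10-trienoate | CC(C)(C)[Si](OC/C=C(\C)CC/C=C(\C)CC/C=C(/C[C@@H](C=C(C)C)O[Si](C)(C)C(C)(C)C)C(=O)OC)(c1ccccc1)c1ccccc1 | intermediate
17 | methyl (2Z,6E,10E)-12-hydroxy-2-[(2S)-2-hydroxy-4-methylpent-3-en-1-yl]-6,10-dimethyldodeca-2,6,10-trienoate | OC/C=C(\C)CC/C=C(\C)CC/C=C(/C[C@@H](C=C(C)C)O)C(=O)OC | intermediate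
18 | (3Z,5S)-3-[(4E,8E)-10-hydroxy-4,8-dimethyldeca-4,8-dien-1-ylidene]-5-(2-methylprop-1-en-1-yl)oxolan-2-one | OC/C=C(\C)CC/C=C(\C)CC/C=C1/C[C@@H](C=C(C)C)OC1=O | intermediate
19 | (3Z,5S)-3-[(4E,8E)-10-bromo-4,8-dimethyldeca-4,8-dien-1-ylidene]-5-(2-methylprop-1-en-1-yl)oxolan-2-one | BrC/C=C(\C)CC/C=C(\C)CC/C=C1/C[C@@H](C=C(C)C)OC1=O | intermediate
20 | 2,2-dimethyl-1,3-dioxan-5-one | CC1(C)OCC(=O)CO1 | starting material
21 | (2R)-2-(methoxymethyl)pyrrolidin-1-amine (RAMP) | COC[C@H]1CCCN1N | starting material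
22 | (2R)-N-(2,2-dimethyl-1,3-dioxan-5-ylidene)-2-(methoxymethyl)pyrrolidin-1-amine | COC[C@H]1CCCN1N=C1COC(C)(C)OC1 | intermediate
23 | lithium azaenolate of 22: lithium (2,2-dimethyl-4H-1,3-dioxin-5-yl)[(2R)-2-(methoxymethyl)pyrrolidin-1-yl]azanide | [Li+].COC[C@H]1CCCN1[N-]C1=COC(C)(C)OC1 | intermediate
24 | (3Z,5S)-3-[(4E,8E)-10-[(4R,5Z)-5-{[(2R)-2-(methoxymethyl)pyrrolidin-1-yl]imino}-2,2-dimethyl-1,3-dioxan-4-yl]-4,8-dimethyldeca-4,8-dien-1-ylidene]-5-(2-methylprop-1-en-1-yl)oxolan-2-one | COC[C@H]1CCCN1/N=C2/COC(C)(C)O[C@@H]2C/C=C(\C)CC/C=C(\C)CC/C=C3/C[C@@H](C=C(C)C)OC3=O | intermediate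
25 | (3Z,5S)-3-{(4E,8E)-10-[(4R)-2,2-dimethyl-5-oxo-1,3-dioxan-4-yl]-4,8-dimethyldeca-4,8-dien-1-ylidene}-5-(2-methylprop-1-en-1-yl)oxolan-2-one | O=C1COC(C)(C)O[C@@H]1C/C=C(\C)CC/C=C(\C)CC/C=C2/C[C@@H](C=C(C)C)OC2=O | intermediate
26 | methyl (2E)-2-[(4R)-4-{(2E,6E)-3,7-dimethyl-10-[(3Z,5S)-5-(2-methylprop-1-en-1-yl)-2-oxooxolan-3-ylidene]deca-2,6-dien-1-yl}-2,2-dimethyl-1,3-dioxan-5-ylidene]acetate | COC(=O)/C=C1\COC(C)(C)O[C@@H]1C/C=C(\C)CC/C=C(\C)CC/C=C2/C[C@@H](C=C(C)C)OC2=O | intermediate
27 | methyl (2E,4R,6E,10E)-4-hydroxy-3-(hydroxymethyl)-7,11-dimethyl-14-[(3Z,5S)-5-(2-methylprop-1-en-1-yl)-2-oxooxolan-3-ylidene]tetradeca-2,6,10-trienoate | COC(=O)/C=C(\CO)[C@H](O)C/C=C(\C)CC/C=C(\C)CC/C=C1/C[C@@H](C=C(C)C)OC1=O | intermediate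
28 | 4-{(1R,3E,7E)-1-hydroxy-4,8-dimethyl-11-[(3Z,5S)-5-(2-methylprop-1-en-1-yl)-2-oxooxolan-3-ylidene]undeca-3,7-dien-1-yl}furan-2(5H)-one | O[C@H](C/C=C(\C)CC/C=C(\C)CC/C=C1/C[C@@H](C=C(C)C)OC1=O)C1=CC(=O)OC1 | intermediate
29 | (1R,3E,7E)-4,8-dimethyl-11-[(3Z,5S)-5-(2-methylprop-1-en-1-yl)-2-oxooxolan-3-ylidene]-1-(5-oxo-2,5-dihydrofuran-3-yl)undeca-3,7-dien-1-yl acetate | CC(=O)O[C@H](C/C=C(\C)CC/C=C(\C)CC/C=C1/C[C@@H](C=C(C)C)OC1=O)C1=CC(=O)OC1 | target

**Count**

Total: 18 steps. Longest linear sequence: 13 steps (steps 5–12, then 14–18).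

**Steps most likely to fail**

Step 14. The azaenolate may add to the alkylidene lactone (conjugate or acyl addition) or be quenched by proton transfer from it, in competition with allylic displacement. The fallback keeps the lactone away from the azaenolate by reversing the order of assembly; it sets out from 1 and 22 and rejoins the route at 28.
- Farnesol 1 is converted with CBr4 and PPh3 into (2E,6E)-farnesyl bromide F1, which alkylates azaenolate 23 under the conditions of step 14 to give the (4R)-farnesyl hydrazone F2.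
- Aqueous oxalic acid gives the ketone F3, and Ph3P=CHCO2Me the ylidene ester F4.
- NBS in aqueous THF gives the terminal bromohydrin F5, and K2CO3 in MeOH the terminal epoxide F6.
- Periodic acid followed by aqueous acetic acid cleaves the epoxide, removes the acetonide and closes ring A, giving the hydroxy butenolide aldehyde F7.
- Still–Gennari olefination of F7 with the potassium carbanion 15 gives the Z-enoate F8, and HF·pyridine removes the silyl group and closes ring B to give 28.

Step 10. Addition of the hindered carbanion may be slow or partly reversible, eroding kinetic control and giving E/Z mixtures. The fallback builds the Z alkene stereospecifically from an alkyne; it sets out from 5 and 10 (through triflate 12) and rejoins at 18.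
- Seyferth–Gilbert homologation of 5 with the Ohira–Bestmann reagent (K2CO3, MeOH) gives the terminal alkyne F9.
- Its lithium acetylide (n-BuLi, THF/DMPU) is alkylated by triflate 12 to the internal alkyne F10, and Bu4NF frees both hydroxyls to give the diol F11.
- Hydroxyl-directed trans-hydrostannation (Bu3SnH, [Cp*RuCl]4 cat.) should place tin on the alkyne carbon nearer the secondary hydroxyl and trans to the new hydrogen, giving the alkenylstannane F12.
- Iododestannylation with I2 gives the Z-iodoalkene F13 with retention, and carbonylative lactonisation (CO, Pd(PPh3)4, K2CO3) closes ring B to 18 with the chain cis to the carbonyl by construction.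

Step 16. Olefination of the α-branched ketone may be slow, allowing epimerisation at C4 of the dioxanone, or may give some of the other alkene geometry, which would then lactonise onto the secondary hydroxyl. The fallback closes ring A from the free keto diol; it sets out from 25 and rejoins at 28.
- Acetonide hydrolysis of 25 with aqueous acetic acid gives the keto diol F14.
- Ph3P=C=C=O (triphenylphosphoranylideneketene) in warm toluene acylates the less hindered primary hydroxyl, and the resulting ester ylide closes ring A on the ketone by intramolecular Wittig reaction to give 28.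

**Further compounds**

F1 | step 14 | (2E,6E)-1-bromo-3,7,11-trimethyldodeca-2,6,10-triene (farnesyl bromide) | BrC/C=C(\C)CC/C=C(\C)CCC=C(C)C
F2 | step 14 | (2R)-N-{(4R,5Z)-2,2-dimethyl-4-[(2E,6E)-3,7,11-trimethyldodeca-2,6,10-trien-1-yl]-1,3-dioxan-5-ylidene}-2-(methoxymethyl)pyrrolidin-1-amine | COC[C@H]1CCCN1/N=C2/COC(C)(C)O[C@@H]2C/C=C(\C)CC/C=C(\C)CCC=C(C)C
F3 | step 14 | (4R)-2,2-dimethyl-4-[(2E,6E)-3,7,11-trimethyldodeca-2,6,10-trien-1-yl]-1,3-dioxan-5-one | O=C1COC(C)(C)O[C@@H]1C/C=C(\C)CC/C=C(\C)CCC=C(C)C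
F4 | step 14 | methyl (2E)-2-{(4R)-2,2-dimethyl-4-[(2E,6E)-3,7,11-trimethyldodeca-2,6,10-trien-1-yl]-1,3-dioxan-5-ylidene}acetate | COC(=O)/C=C1\COC(C)(C)O[C@@H]1C/C=C(\C)CC/C=C(\C)CCC=C(C)C
F5 | step 14 | terminal bromohydrin of F4 (10-bromo-11-hydroxy, both C10 epimers) | COC(=O)/C=C1\COC(C)(C)O[C@@H]1C/C=C(\C)CC/C=C(\C)CCC(Br)C(C)(C)O
F6 | step 14 | terminal 10,11-epoxide of F4 (both C10 epimers) | COC(=O)/C=C1\COC(C)(C)O[C@@H]1C/C=C(\C)CC/C=C(\C)CCC2OC2(C)C
F7 | step 14 | (4E,8E,11R)-11-hydroxy-4,8-dimethyl-11-(5-oxo-2,5-dihydrofuran-3-yl)undeca-4,8-dienal | O[C@H](C/C=C(\C)CC/C=C(\C)CCC=O)C1=CC(=O)OC1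
F8 | step 14 | methyl (2Z,6E,10E,13R)-2-[(2S)-2-(tert-butyldimethylsilyloxy)-4-methylpent-3-en-1-yl]-13-hydroxy-6,10-dimethyl-13-(5-oxo-2,5-dihydrofuran-3-yl)trideca-2,6,10-trienoate | O[C@H](C/C=C(\C)CC/C=C(\C)CC/C=C(/C[C@@H](C=C(C)C)O[Si](C)(C)C(C)(C)C)C(=O)OC)C1=CC(=O)OC1
F9 | step 10 | tert-butyl{[(2E,6E)-3,7-dimethylundeca-2,6-dien-10-yn-1-yl]oxy}diphenylsilane | CC(C)(C)[Si](OC/C=C(\C)CC/C=C(\C)CCC#C)(c1ccccc1)c1ccccc1
F10 | step 10 | (2E,6E,13S)-13-(tert-butyldimethylsilyloxy)-1-(tert-butyldiphenylsilyloxy)-3,7,15-trimethylhexadeca-2,6,14-trien-10-yne | CC(C)(C)[Si](OC/C=C(\C)CC/C=C(\C)CCC#CC[C@@H](C=C(C)C)O[Si](C)(C)C(C)(C)C)(c1ccccc1)c1ccccc1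
F11 | step 10 | (2E,6E,13S)-3,7,15-trimethylhexadeca-2,6,14-trien-10-yne-1,13-diol | OC/C=C(\C)CC/C=C(\C)CCC#CC[C@@H](C=C(C)C)O
F12 | step 10 | (2E,6E,10Z,13S)-3,7,15-trimethyl-11-(tributylstannyl)hexadeca-2,6,10,14-tetraene-1,13-diol | OC/C=C(\C)CC/C=C(\C)CC/C=C(/C[C@@H](C=C(C)C)O)[Sn](CCCC)(CCCC)CCCC
F13 | step 10 | (2E,6E,10Z,13S)-11-iodo-3,7,15-trimethylhexadeca-2,6,10,14-tetraene-1,13-diol | OC/C=C(\C)CC/C=C(\C)CC/C=C(/C[C@@H](C=C(C)C)O)I
F14 | step 16 | (3Z,5S)-3-[(4E,8E,11R)-11,13-dihydroxy-4,8-dimethyl-12-oxotrideca-4,8-dien-1-ylidene]-5-(2-methylprop-1-en-1-yl)oxolan-2-one | OCC(=O)[C@H](O)C/C=C(\C)CC/C=C(\C)CC/C=C1/C[C@@H](C=C(C)C)OC1=O
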